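## Retrosynthetic overview

1. Ring B (the cyclopentane) is opened at the C-1–C-7a bond (indene numbering). The last step is a cation–olefin closure of a tertiary cation onto a tetrasubstituted cyclohexene, ended by loss of H-4. This is the second C–C bond and the termination of the presumed biogenetic (3+2) union of two C10 units.
2. The first biogenetic bond (acid α-carbon to the exocyclic allyl terminus) is made beforehand, with the natural polarity, by enantioselective α-allylation of a geranic-acid dienediolate. This sets C-2, which then steers C-1 and C-7a.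
3. The acid half comes from geranic acid (ozonolysis, then Z-selective β-oxido-ylide hydroxymethylation). The allyl bromide half comes from 2,2-dimethylcyclohexanone.
4. Ring order: ring A (six-membered) is carried in from the commercial ketone; ring B (five-membered) is formed last and gives the target directly.

Assumption: the skeleton is irregular (two C10 units), and its biogenesis is taken to be a stepwise cationic (3+2) annulation between the exocyclic allyl cation of a cyclogeranyl-type unit and the 2,3-alkene of a (Z)-terminally oxygenated geranic acid unit, ended by loss of H-4.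

## Route

Step 1
Reactants: 1 2,2-dimethylcyclohexan-1-one
Product: 2 2,2-dimethyl-6-methylidenecyclohexan-1-one
Conditions: (CH2O)n, i-Pr2NH·CF3CO2H (1 equiv), CF3CO2H (10 mol%), THF, reflux; used at once
Reagents that add atoms: paraformaldehyde (formaldehyde), C=O
Why: Amine-salt-mediated Mannich-type α-methylenation takes place only at C-6, the sole enolisable position, and creates no stereocentre.

Step 2
Reactants: 2 2,2-dimethyl-6-methylidenecyclohexan-1-one
Product: 3 (±)-1,2,2-trimethyl-6-methylidenecyclohexan-1-ol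
Conditions: MeLi, CeCl3, THF, −78 °C; aq. NH4Cl
Reagents that add atoms: methyllithium, [Li]C
Why: Organocerium 1,2-addition to the hindered exo-methylene ketone gives the tertiary allylic alcohol without conjugate addition; the new stereocentre is racemic and is erased in step 3.

Step 3
Reactants: 3 (±)-1,2,2-trimethyl-6-methylidenecyclohexan-1-ol
Product: 4 1-(bromomethyl)-2,3,3-trimethylcyclohex-1-ene
Conditions: PBr3 (0.4 equiv), pyridine (cat.), Et2O, −10 → 0 °C
Reagents that add atoms: phosphorus tribromide, BrP(Br)Br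
Why: Bromination with allylic transposition (SN2′, as in linalool → geranyl bromide) gives the more stable primary allylic bromide with the tetrasubstituted ring alkene and removes the stereocentre.

Step 4
Reactants: 5 (2E)-3,7-dimethylocta-2,6-dienoic acid (geranic acid)
Product: 7 (2E)-3-methyl-6-oxohex-2-enoic acid, via ozonide 6 (not isolated)
Conditions: O3 (1 equiv, Sudan Red 7B end point), CH2Cl2, −78 °C; Me2S, −78 °C → rt
Reagents that add atoms: ozone, [O-][O+]=O
Why: Criegee ozonolysis with one equivalent of ozone cleaves only the electron-rich 6,7-alkene, the acid-conjugated 2,3-alkene being far less reactive, and reductive work-up gives the aldehyde with the 2E geometry untouched.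

Step 5
Reactants: 7 (2E)-3-methyl-6-oxohex-2-enoic acid
Product: 10 (2E,6Z)-8-hydroxy-3,7-dimethylocta-2,6-dienoic acid, via lithium betaine 8 (not isolated), via β-oxido ylide 9 (not isolated)
Conditions: LiN(SiMe3)2 (1.0 equiv), THF, −78 °C; Ph3P=CHCH3 (from EtPPh3Br, n-BuLi), −78 °C; n-BuLi (1.1 equiv), −78 → −30 °C; (CH2O)n, 0 °C → rt; 1 M HCl
Reagents that add atoms: ethyltriphenylphosphonium bromide, CC[P+](c1ccccc1)(c1ccccc1)c1ccccc1.[Br-]; paraformaldehyde (formaldehyde), C=O
Why: Wittig–Schlosser β-oxido-ylide olefination in its hydroxymethylation variant: the betaine is deprotonated at carbon, the ylide is trapped by formaldehyde, and loss of Ph3PO with the aldehyde oxygen leaves the chain trans to the ylide methyl, so the CH2OH is cis to the chain (6Z); the lithium carboxylate is inert at −78 °C.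

Step 6
Reactants: 10 (2E,6Z)-8-hydroxy-3,7-dimethylocta-2,6-dienoic acid; 4 1-(bromomethyl)-2,3,3-trimethylcyclohex-1-ene
Product: 12 (2S,6Z)-8-hydroxy-7-methyl-3-methylidene-2-[(2,3,3-trimethylcyclohex-1-en-1-yl)methyl]oct-6-enoic acid, via trilithium dienediolate 11 (not isolated)
Conditions: (R,R)-tetramine 1TA [N,N′-bis((1R)-1-phenyl-2-(piperidin-1-yl)ethyl)propane-1,3-diamine] (1.05 equiv), n-BuLi (5.1 equiv), THF, 0 °C; 4 (1.3 equiv), −78 → −40 °C; 1 M HCl (amine recovered)
Reagents that add atoms: none
Why: Enantioselective enediolate alkylation with a chiral dilithium amide as traceless auxiliary: γ-deprotonation at the 3-methyl (cis to the carboxylate) gives the cross-conjugated dienediolate, which the primary allylic bromide alkylates at the α-carbon (SN2, as in lavandulic acid synthesis), and the mixed aggregate with the (R,R)-amide exposes one face so that C-2 forms as S (sense assigned by analogy with arylacetic and 3-alkenoic acids; the (S,S)-amine gives the antipode).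

Step 7
Reactants: 12 (2S,6Z)-8-hydroxy-7-methyl-3-methylidene-2-[(2,3,3-trimethylcyclohex-1-en-1-yl)methyl]oct-6-enoic acid
Product: 14 (2S,6Z)-8-(acetyloxy)-7-methyl-3-methylidene-2-[(2,3,3-trimethylcyclohex-1-en-1-yl)methyl]oct-6-enoic acid, via mixed anhydride 13 (not isolated)
Conditions: Ac2O (2.5 equiv), pyridine, 0 °C → rt; then H2O/THF, rt
Reagents that add atoms: acetic anhydride, CC(=O)OC(C)=O
Why: Pyridine-mediated acetylation acylates the primary allylic alcohol and, transiently, the carboxyl group, and water then hydrolyses only the mixed anhydride; C-2 and both alkene geometries are untouched.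

Step 8
Reactants: 14 (2S,6Z)-8-(acetyloxy)-7-methyl-3-methylidene-2-[(2,3,3-trimethylcyclohex-1-en-1-yl)methyl]oct-6-enoic acid
Product: 17 (1R,2S,7aS)-1-[(3Z)-5-(acetyloxy)-4-methylpent-3-en-1-yl]-1,7,7,7a-tetramethyl-2,3,5,6,7,7a-hexahydro-1H-indene-2-carboxylic acid (target), via tertiary cation 15 (not isolated), via ring-fusion cation 16 (not isolated)
Conditions: C36H52CoN2O2 [trans-N,N′-bis(3,5-di-tert-butylsalicylidene)cyclohexane-1,2-diamine cobalt complex, divalent cobalt, matched enantiomer] (5 mol%), N-fluoro-2,4,6-trimethylpyridinium tetrafluoroborate (1.3 equiv), PhSiH3 (1.2 equiv), PhCF3, 0 °C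
Reagents that add atoms: none
Why: Proposed new method: the cobalt hydride formed from the salen complex, the N–F oxidant and PhSiH3 delivers H• only to the 1,1-disubstituted alkene (tetra- and trisubstituted alkenes react far more slowly), and one-electron oxidation of the tertiary alkylcobalt gives the chain C-3 cation 15 with no free Brønsted acid, so the six-ring closure that protonation of the ring alkene would start is shut off; the only π-nucleophile within reach is the tetrasubstituted alkene, whose methyl-bearing carbon closes ring B (5-endo cation–olefin cyclisation, the second C–C bond of the biogenetic (3+2) annulation) to give cation 16, and the collidine set free removes the axial H-4 (the C-3 hydrogens sit next to the carboxyl-bearing carbon and are more shielded; the bridged γ-lactone is strained); C-7a is set because the carboxyl group takes the exo position of the envelope-like transition state, which puts it cis to the methyl that was cis to the tether on the alkene, and C-1 because the longer chain on the cation turns to the face away from the carboxyl group, a choice the chiral ligand is expected to reinforce; closest known reactions: cobalt–salen/N-fluoropyridinium/silane radical–polar crossover hydroalkoxylation and hydroarylation of unactivated alkenes, HAT-initiated polyene cyclisations, and acid-mediated cation–olefin cyclisations.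

## Compound list

1 | 2,2-dimethylcyclohexan-1-one | CC1(C)CCCCC1=O | starting material
2 | 2,2-dimethyl-6-methylidenecyclohexan-1-one | C=C1CCCC(C)(C)C1=O | intermediate
3 | (±)-1,2,2-trimethyl-6-methylidenecyclohexan-1-ol | C=C1CCCC(C)(C)C1(C)O | intermediate
4 | 1-(bromomethyl)-2,3,3-trimethylcyclohex-1-ene | BrCC1=C(C)C(C)(C)CCC1 | intermediate
5 | (2E)-3,7-dimethylocta-2,6-dienoic acid (geranic acid) | CC(C)=CCC/C(C)=C/C(=O)O | starting material
6 | (2E)-5-(5,5-dimethyl-1,2,4-trioxolan-3-yl)-3-methylpent-2-enoic acid (ozonide, not isolated) | CC1(C)OOC(CC/C(C)=C/C(=O)O)O1 | intermediate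
7 | (2E)-3-methyl-6-oxohex-2-enoic acid | O=CCC/C(C)=C/C(=O)O | intermediate
8 | lithium (2E)-3-methyl-6-oxido-7-(triphenylphosphaniumyl)oct-2-enoate (betaine, not isolated) | CC(C([O-])CC/C(C)=C/C([O-])=O)[P+](c1ccccc1)(c1ccccc1)c1ccccc1.[Li+] | intermediate
9 | dilithium (2E)-3-methyl-6-oxido-7-(triphenylphosphoranylidene)oct-2-enoate (β-oxido ylide, not isolated) | CC(C([O-])CC/C(C)=C/C([O-])=O)=P(c1ccccc1)(c1ccccc1)c1ccccc1.[Li+].[Li+] | intermediate
10 | (2E,6Z)-8-hydroxy-3,7-dimethylocta-2,6-dienoic acid | OC/C(C)=C\CC/C(C)=C/C(=O)O | intermediate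
11 | trilithium (6Z)-7-methyl-3-methylidene-8-oxidoocta-1,6-diene-1,1-bis(olate) (not isolated) | [Li+].[Li+].[Li+].[O-]C([O-])=CC(=C)CC/C=C(C)\C[O-] | intermediate
12 | (2S,6Z)-8-hydroxy-7-methyl-3-methylidene-2-[(2,3,3-trimethylcyclohex-1-en-1-yl)methyl]oct-6-enoic acid | OC/C(C)=C\CCC(=C)[C@H](CC1=C(C)C(C)(C)CCC1)C(=O)O | intermediate
13 | acetic (2S,6Z)-8-(acetyloxy)-7-methyl-3-methylidene-2-[(2,3,3-trimethylcyclohex-1-en-1-yl)methyl]oct-6-enoic anhydride (not isolated) | CC(=O)OC/C(C)=C\CCC(=C)[C@H](CC1=C(C)C(C)(C)CCC1)C(=O)OC(C)=O | intermediate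
14 | (2S,6Z)-8-(acetyloxy)-7-methyl-3-methylidene-2-[(2,3,3-trimethylcyclohex-1-en-1-yl)methyl]oct-6-enoic acid | CC(=O)OC/C(C)=C\CCC(=C)[C@H](CC1=C(C)C(C)(C)CCC1)C(=O)O | intermediate
15 | chain C-3 tertiary carbocation of 14 (exo-methylene now CH3; C-2 unchanged; not isolated) | CC(=O)OC/C(C)=C\CC[C+](C)[C@H](CC1=C(C)C(C)(C)CCC1)C(=O)O | intermediate
16 | C-3a (ring-fusion) tertiary carbocation of the hydrindane, configured as 17 at C-1, C-2 and C-7a (not isolated) | CC(=O)OC/C(C)=C\CC[C@]1(C)[C@@H](C(=O)O)C[C+]2CCCC(C)(C)[C@@]21C | intermediate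
17 | (1R,2S,7aS)-1-[(3Z)-5-(acetyloxy)-4-methylpent-3-en-1-yl]-1,7,7,7a-tetramethyl-2,3,5,6,7,7a-hexahydro-1H-indene-2-carboxylic acid | CC(=O)OC/C(C)=C\CC[C@]1(C)[C@@H](C(=O)O)CC2=CCCC(C)(C)[C@@]21C | target

## Step count and risks

Total steps: 8. Longest linear sequence: 6 steps (1 → 2 → 3 → 4 → 12 → 14 → 17; the geranic acid branch is 5 steps).

**Step 8 (most likely to fail).** The 5-endo closure must forge two adjacent quaternary carbons. Four things can go wrong:
- Cation 15 may simply lose a proton before it cyclises.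
- Cation 16 may lose H-3 instead of H-4, giving the cyclopentene isomer.
- The carboxyl group may capture either cation as a lactone.
- The methyl/chain face selectivity at C-1 may be only moderate.

Fallback, from 14 back to 17: the acid is masked and the cation is made by ionising an isolated tertiary chloride instead of by radical–polar crossover. 14 is esterified with 2-(trimethylsilyl)ethanol (carbodiimide coupling) to give 2-(trimethylsilyl)ethyl (2S,6Z)-8-(acetyloxy)-7-methyl-3-methylidene-2-[(2,3,3-trimethylcyclohex-1-en-1-yl)methyl]oct-6-enoate F1. Cobalt-catalysed Markovnikov hydrochlorination of the 1,1-disubstituted alkene (Co(BF4)2·6H2O, salen-type ligand, TsCl, PhSiH3, EtOH) gives the tertiary chloride 2-(trimethylsilyl)ethyl (2R,6Z)-8-(acetyloxy)-3-chloro-3,7-dimethyl-2-[(2,3,3-trimethylcyclohex-1-en-1-yl)methyl]oct-6-enoate F2. AgBF4 with 2,6-di-tert-butyl-4-methylpyridine in CH2Cl2 at −78 °C ionises F2, and the same closure gives the bicyclic ester 2-(trimethylsilyl)ethyl (1R,2S,7aS)-1-[(3Z)-5-(acetyloxy)-4-methylpent-3-en-1-yl]-1,7,7,7a-tetramethyl-2,3,5,6,7,7a-hexahydro-1H-indene-2-carboxylate F3. Here there is no carboxyl nucleophile, and the low temperature should sharpen the face selectivity. Bu4NF buffered with AcOH removes the ester to give 17.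

**Step 6.** The trianion carries a remote lithium alkoxide that may disturb the chiral aggregate. The sense and level of induction for this dienediolate rest on analogy. Some γ-alkylation is possible.

Fallback, from 10 back to 12, using a covalent auxiliary: 10 is silylated (t-BuMe2SiCl, imidazole; K2CO3/MeOH work-up) to (2E,6Z)-8-[(tert-butyldimethylsilyl)oxy]-3,7-dimethylocta-2,6-dienoic acid F4. Pivaloyl mixed anhydride and lithiated (4S)-4-benzyl-1,3-oxazolidin-2-one give (4S)-4-benzyl-3-[(2E,6Z)-8-[(tert-butyldimethylsilyl)oxy]-3,7-dimethylocta-2,6-dienoyl]-1,3-oxazolidin-2-one F5. NaN(SiMe3)2 at −78 °C then 4 gives, by deconjugative α-alkylation anti to the benzyl group, (4S)-4-benzyl-3-[(2S,6Z)-8-[(tert-butyldimethylsilyl)oxy]-7-methyl-3-methylidene-2-[(2,3,3-trimethylcyclohex-1-en-1-yl)methyl]oct-6-enoyl]-1,3-oxazolidin-2-one F6. LiOH/H2O2 gives (2S,6Z)-8-[(tert-butyldimethylsilyl)oxy]-7-methyl-3-methylidene-2-[(2,3,3-trimethylcyclohex-1-en-1-yl)methyl]oct-6-enoic acid F7, and Bu4NF gives 12.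

**Step 5.** The strongly basic β-oxido-ylide sequence runs on a substrate with a free carboxylate and an enolisable aldehyde, and the Z/E ratio may erode.

Fallback, from 7 back to 10: Still–Gennari olefination of 7 with ethyl 2-[bis(2,2,2-trifluoroethoxy)phosphoryl]propanoate (KN(SiMe3)2 2.2 equiv, 18-crown-6, THF, −78 °C) gives (2E,6Z)-8-ethoxy-3,7-dimethyl-8-oxoocta-2,6-dienoic acid F8. i-Bu2AlH (3.5 equiv, −78 °C) reduces the ester in the presence of the aluminium carboxylate to give 10.

## Further compounds

F1 | step 8 | 2-(trimethylsilyl)ethyl (2S,6Z)-8-(acetyloxy)-7-methyl-3-methylidene-2-[(2,3,3-trimethylcyclohex-1-en-1-yl)methyl]oct-6-enoate | CC(=O)OC/C(C)=C\CCC(=C)[C@H](CC1=C(C)C(C)(C)CCC1)C(=O)OCC[Si](C)(C)C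
F2 | step 8 | 2-(trimethylsilyl)ethyl (2R,6Z)-8-(acetyloxy)-3-chloro-3,7-dimethyl-2-[(2,3,3-trimethylcyclohex-1-en-1-yl)methyl]oct-6-enoate (C-3 epimers) | CC(=O)OC/C(C)=C\CCC(C)(Cl)[C@H](CC1=C(C)C(C)(C)CCC1)C(=O)OCC[Si](C)(C)C
F3 | step 8 | 2-(trimethylsilyl)ethyl (1R,2S,7aS)-1-[(3Z)-5-(acetyloxy)-4-methylpent-3-en-1-yl]-1,7,7,7a-tetramethyl-2,3,5,6,7,7a-hexahydro-1H-indene-2-carboxylate | CC(=O)OC/C(C)=C\CC[C@]1(C)[C@@H](C(=O)OCC[Si](C)(C)C)CC2=CCCC(C)(C)[C@@]21C
F4 | step 6 | (2E,6Z)-8-[(tert-butyldimethylsilyl)oxy]-3,7-dimethylocta-2,6-dienoic acid | CC(C)(C)[Si](C)(C)OC/C(C)=C\CC/C(C)=C/C(=O)O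
F5 | step 6 | (4S)-4-benzyl-3-[(2E,6Z)-8-[(tert-butyldimethylsilyl)oxy]-3,7-dimethylocta-2,6-dienoyl]-1,3-oxazolidin-2-one | CC(C)(C)[Si](C)(C)OC/C(C)=C\CC/C(C)=C/C(=O)N1[C@@H](Cc2ccccc2)COC1=O
F6 | step 6 | (4S)-4-benzyl-3-[(2S,6Z)-8-[(tert-butyldimethylsilyl)oxy]-7-methyl-3-methylidene-2-[(2,3,3-trimethylcyclohex-1-en-1-yl)methyl]oct-6-enoyl]-1,3-oxazolidin-2-one | CC(C)(C)[Si](C)(C)OC/C(C)=C\CCC(=C)[C@H](CC1=C(C)C(C)(C)CCC1)C(=O)N1[C@@H](Cc2ccccc2)COC1=O
F7 | step 6 | (2S,6Z)-8-[(tert-butyldimethylsilyl)oxy]-7-methyl-3-methylidene-2-[(2,3,3-trimethylcyclohex-1-en-1-yl)methyl]oct-6-enoic acid | CC(C)(C)[Si](C)(C)OC/C(C)=C\CCC(=C)[C@H](CC1=C(C)C(C)(C)CCC1)C(=O)O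
F8 | step 5 | (2E,6Z)-8-ethoxy-3,7-dimethyl-8-oxoocta-2,6-dienoic acid | CCOC(=O)/C(C)=C\CC/C(C)=C/C(=O)O
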